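The numbers come from no measurement; the rest is arithmetic.

A small charge of substrate, 0.19 M, draws its partner from a reagent stock in a second phase. Reagent crosses into the reaction phase, where part of it rests as dormant form. There it makes target from substrate. Target then partitions into the second phase, decays to decomposed and over-reaction product, and couples with substrate to side product.

substrate 0.19 M; reagent in the second phase 3.00 equiv; time 40 min; volume of the second phase over the first 2.0

1. the target and product in the second phase together standing at 40 min, as a percentage of the substrate charged
2. the change that raises the amount of target and product in the second phase together at 40 min, in percent of the substrate charged most ("none" if none brings more than 2 percentage points) (Monday's / Sunday's / Friday's / none)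
3. amount of target and product in the second phase together at 40 min, in percent of the substrate charged, after Sunday's

- percent here means substrate units held: one side product counts as two
- what is said of target includes product in the second phase
- in the second phase: reagent in the second phase, product in the second phase; everything else is in the first
- charges count per volume of the first phase; a concentration in a rate is the amount of a species over the volume of its own phase; every rate counts per litre of the first phase
- run time (flask): 40 min

    reagent in the reaction phase ⇌ reagent in the second phase, rate k1*([reagent in the reaction phase] - [reagent in the second phase]/K1) per volume of the first phase (K1 = 1.7, k1 = 0.25 min⁻¹)
    substrate + reagent in the reaction phase → target (k2 = 0.77 M⁻¹ min⁻¹)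
    target ⇌ product in the second phase, rate k3*([target] - [product in the second phase]/K3) per volume of the first phase (K3 = 0.21, k3 = 6.7 min⁻¹)
    target → decomposed product (k4 = 0.067 min⁻¹)
    reagent in the reaction phase ⇌ dormant form (K5 = 0.44, k5 = 0.046 min⁻¹)
    target → over-reaction product (k6 = 0.0035 min⁻¹)
    substrate + target → side product (k7 = 0.95 M⁻¹ min⁻¹)

Work with the fraction left. Target transfer is far faster than its decay, so the pool of target and product in the second phase keeps a steady 70.4% of itself in the reaction phase, and that part decays. Call this share times the two first-order decay constants the pool's loss constant, 0.0496 min⁻¹, a half-life of 14.0 min. Counting one equivalent spent and spreading the remaining reagent over its three forms, I give substrate a pseudo-first-order constant of 0.0605 min⁻¹, and 0.151 min⁻¹ in Sunday's flask. Both flasks carry the same factor, 13.8% left after 40 min. Sunday's flask spends its substrate faster, but its target then ages longer in the pool. For an intermediate between two first-order steps, coupling ignored, I get 26.9% for the flask and 20.1% after Sunday's. Both figures leave coupling out, which I can't carry by hand. Sunday's lowers my figure and neither transfer coefficient enters it, so I commit to none as the best change.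

The forecast, below my figure, gives 12.2% (range 11% to 13.4%), 12.3% after Sunday's (11% to 13.8%) and none as the best change, holding that “Target transfer is fast, so the phases stay equilibrated”.

The simulation gives 12.7%, and 12.5% after Sunday's. The best change is none: Monday's brings 0 percentage points, Sunday's −0.18 points, Friday's −0.69 points.

Two losses act together in the flask: the run without coupling gives 28.3%, close to my 26.9%, and the run without decomposition gives 35.2%. From 12.7% the loss constant leaves 1.75% at 80.0 min, against 2.39% read, with 3.4% of substrate still to react at 40 min.

Near its top the pool stands where making equals loss: the making constant times reagent times the fraction of substrate left, over the loss constant plus the share's coupling term. In the flask read at 15 min, with 32.5% of substrate left and 0.0846 M of reagent in the reaction phase, this gives 23.3%. The simulation reads 23.1%.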